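All runs come from a simulation with made-up constants; noise was put on by code.

Count, for each flask, the X-hours that the average J has sat through, and let one constant turn them into reacted J.

all flasks: J 0.051 M (fed, over 2.5 h)

| flask | X | remark | time |
|---|---|---|---|
| Tuesday's | 0.072 M | run made earlier; the fed solution adds 0.25 times the starting volume |  |
| Sunday's | 0.091 M | run made earlier; the fed solution adds 0.25 times the starting volume |  |
| Monday's | 0.10 M | run made earlier; the fed solution adds 0.25 times the starting volume |  |
| ochre | 0.0760 M | the fed solution adds 0.25 times the starting volume | 5.0 h |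
| violet | 0.110 M | the fed solution adds 0.25 times the starting volume | 5.0 h |

| run | time / h | J / % | D / % |
|---|---|---|---|
| Tuesday's | 0.333 | 13.9 | 0 |
| Tuesday's | 0.833 | 33.8 | 1.6 |
| Tuesday's | 1.50 | 55.7 | 3.4 |
| Tuesday's | 2.50 | 87.4 | 6.1 |
| Sunday's | 0.333 | 12.3 | 1.9 |
| Sunday's | 0.833 | 30.3 | 1.8 |
| Sunday's | 1.50 | 53.4 | 1.1 |
| Sunday's | 2.50 | 87.3 | 8.5 |
| Monday's | 0.333 | 12.9 | 1.1 |
| Monday's | 0.833 | 32.0 | 0 |
| Monday's | 1.50 | 55.4 | 3.1 |
| Monday's | 2.50 | 84.6 | 7.2 |

(standard deviation of a reading: 1 percentage point)

- part of the J that has reacted at the end, ochre
- part of the J that has reacted at the end, violet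
- what raising the concentration of X from its lowest to its highest value here does to the part of the J that has reacted (changes below 5 percentage points count as none) (no change / it rises / it falls)

- charges are per starting volume, the dose included; the dosed solution carries all of it
- what has gone from J into another species counts as reacted, even if it can come back
- percentages count the whole charge, also what has not yet gone in

1. J enters evenly, so at the end of the feed the average J has been in the flask for 1.25 h. I take c(X) as charged until then; afterwards the feed has diluted it by a factor of 1.25.

2. For a pseudo-first-order loss, J left = exp(−κ × X-hours), whatever c(J) is. Pooling the end-of-feed J of the three runs gives the reading 1.33 M⁻¹ h⁻¹, my X-hour constant κ, the natural-log loss of J per X-hour.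

3. The weak link is order one in X. From Tuesday's run to Monday's, J at the end of the feed differs by 2.8 percentage points, against a scatter of 1 point. I commit to it anyway, and I count no X as used.

4. By my count ochre collects 0.247 M·h, so I estimate 28.0% reacted. Violet collects 0.357 M·h, so I estimate 37.9% reacted. My gap of 9.9 points means that I expect it to rise.

5. The forecast differs: 35% for ochre, 37% for violet, and no change, on the ground that “X therefore looks close to zero order, at least over this range.”

The flasks give 28.2% for ochre and 38.2% for violet, and it rises by 10 points.

    J + X + E → D + 2 E (k = 0.0300 M⁻² s⁻¹)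
    J + X → D + E (k = 2.10 × 10⁻⁴ M⁻¹ s⁻¹)
    J + E ⇌ L, settled at all times (K = 750 M⁻¹)

In ochre at 5.00 h, J + X into D + E uses J 27 times as fast as J + X + E into D + 2 E. By that second step, J in ochre has a half-life of 19 d at that moment, long against the 5.0 h of the run. Carried on, κ leaves 72.0% J in ochre, and the flask holds 71.8%. A flask charged like ochre but with c(X) at 0.30 M, read at the same 5.0 h, collects 0.975 M·h by the same count, so κ gives 72.7% reacted; that flask shows 73.6%.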